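Compound numbers used throughout: 1–24 as defined in the steps and the compound list. Sequoiaflavone is 24, the diene is 13, methyl propiolate is 14 and the key-step product is 16.

## The problem

Sequoiaflavone (24) is a biflavone in which a 5-hydroxy-7-methoxyflavone (rings A and C with aryl ring B) and an apigenin unit (rings D and F with aryl ring E) are joined only through the bond between C3' of ring B and C8'' of ring D. The molecule has no stereocentre and the target structure defines no configuration at the biaryl axis, so the difficulty is regiochemical and steric. C8'' lies between O7'' and the pyranone oxygen O1'', and C3' lies next to O4', so a direct aryl–aryl coupling would join two ortho-oxygenated carbons and would first need a handle at C8'' and not at the equally activated C6''. Of six phenolic oxygens only O7 is methylated, so the methyl ether has to arrive inside a building block and survive the unmasking of the other five. The two 4-pyranones tolerate neither hot alkali (ring opening) nor strong carbon nucleophiles (attack at C2 or C4), the 5-O-benzyl ethers peri to a carbonyl are acid-labile, and the phloroglucinol-type rings are readily attacked by electrophiles. Two features allow the biaryl coupling to be avoided. Ring B carries C2 on C1', C8'' on C3' and oxygen on C4' (oxygen para to the acyl-derived carbon, ortho to the aryl group), which is the pattern a 1-methoxy-3-silyloxybutadiene with the aryl group on C4 gives with a propiolate after loss of methanol, forming C2'–C3' and C1'–C6'. And C8'' is ortho to the oxygen that becomes O1''; in the acetophenone precursor of ring D this is the only free phenol and its allyl ether has one open ortho position, so a Claisen rearrangement can place the first carbon of the future ring B on C8'' with no C6''/C8'' ambiguity.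

## Retrosynthesis

**24 from 23.** The four O–benzyl bonds at O4', O5'', O7'' and O4''' are cut. Benzyl is preferred to alkyl protection because hydrogenolysis cannot touch the O7 methyl ether, whereas any dealkylating reagent would have to tell O7 from its neighbours. Compound 23 is no smaller, but all free phenols except the chelated 5-OH are masked in one uniform way. The forward step must cleave four ethers without reducing either pyranone C2=C3 bond.

**23 from 22, and 22 from 19 (through 21) and 20.** Ring C is opened at O1–C2 and the diketone 22 is cut at C2–C3. Building the methoxyflavone last lets the methyl ether enter with commercial 20 and face only two further steps. Opening ring F instead would leave the hindered, fully substituted ring D to be acylated late. The cut removes rings A and C and leaves a plain benzoic acid, 19. The forward reactions are C-acylation of the polyanion of 20 by acid chloride 21 and an acid cyclodehydration in which the two equivalent phenols of 22 lead to the same flavone.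

**19 from 18, and 18 from 16.** These are functional-group changes only: ester hydrolysis, and exchange of the aryl silyl ether at O4' for a benzyl ether. The silyl ether delivered by the cycloaddition would not survive saponification or the polyanion chemistry, and a benzyl ether joins the final global deprotection.

**16 from 13 and 14 (through 15): the key disconnection.** Ring B is cut at C2'–C3' and C1'–C6'. Cutting C3'–C8'' instead leads to a cross-coupling at a carbon flanked by two oxygens and to the C6''/C8'' halogenation problem. Cutting bonds of ring D leaves both pyranones still to be built. Here ring B shrinks to a four-carbon chain on C8'' plus commercial 14, with the complete apigenin unit already in place. The forward reaction must give the right orientation (C4 of the diene to the β carbon of 14), needs the aryl group on the outside of the s-cis diene, and must shed the methoxy group from 15 to aromatise.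

**13 from 12, 11, 10, 9 and 7.** The O–Si bond, the C–OMe bond of the vinylogous ester and the C–C bond to the ethynyl unit are cut in turn. Ketone 12 has enolisable hydrogens only on the benzylic side, so silylation can give only the 2-silyloxydiene 13. Ynone 11 fixes the β-methoxyvinyl ketone regiochemistry by conjugate addition. It comes from propargylic alcohol 10, which is obtained by ethynylation of aldehyde 9, the oxidative cleavage product of the allyl group in 7. Formylation of a methyl ketone was rejected because it would react at the more acidic benzylic position. The four-carbon chain is thus reduced to an allyl group.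

**7 from 6, and 6 from 4 and 5.** Ring F is cut at O1''–C2'' and C2''–C3''. Polyanion acylation and acid cyclodehydration are preferred to an iodine-mediated chalcone cyclisation, which would endanger the ortho-allylphenol through iodoetherification. Compound 4 has a single free phenol, so only one flavone can form and the allyl group must end on C8''.

**4 from 3, 2 and 1.** The C8''–CH2 bond is cut by a retro-Claisen step, then the O-allyl and the two O-benzyl bonds. A Claisen rearrangement on a 7-O-allylflavone can deliver to C6 or C8. In 3 the allyloxy group has the acetyl-bearing carbon on one side and a single C–H on the other, so the regiochemistry is unambiguous. The forward steps are a chelation-controlled twofold benzylation of 1, allylation of the remaining phenol and a thermal [3,3] shift.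

## Roads not taken

**Alternative 1:** Both pyranones are cut at O1–C2 and O1''–C2'', leading back to the bichalcone A2. In the forward direction iodine in hot DMSO would cyclise and dehydrogenate both 2'-hydroxychalcone units at once to give penta-O-benzylsequoiaflavone A1, one deprotection from the target.
- Merits: the end of this route is shorter and more convergent than the chosen plan, which builds the two heterocycles one after the other, and the oxidative cyclisation is a dependable flavone synthesis.
- Weak points: A2 already contains the C3'–C8'' bond, so the hindered, regiochemically demanding aryl–aryl coupling is only moved earlier. A2 is also unsymmetrical: its biaryl core carries an acetyl group on ring D and a formyl group on ring B, which must undergo two different crossed aldol condensations without self-condensation, and that requires staging or protection.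
- Comparison: A1 is closer to the target than any intermediate of the chosen route. Against this the chosen plan offers a ring B made around an existing C–C bond, no halogenation at C8'' and no metal-mediated coupling of two ortho-oxygenated carbons.

**Alternative 2:** Ring D is cut at C8''–C8a'', C6''–C7'' and C4a''–C8a''. Heating 3-ethoxycyclobutenone A4 with the ring B siloxyalkyne A5 would open the cyclobutenone to a vinylketene, which adds to the alkyne; ring opening, six-electron electrocyclisation and tautomerisation then give the 2-arylphloroglucinol A3 with three different oxygen substituents.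
- Merits: like the chosen plan it makes the biaryl bond by ring synthesis. Its reacting centres are less crowded than the aryl-bearing diene terminus of 13, and the orientation is dictated by ketene chemistry, which is arguably more secure.
- Weak points: A5 is a sensitive ynol ether that needs its own multistep preparation. A3 contains neither pyranone, so the crowded ring D must still be C-acylated between two oxygens and both flavone units built afterwards. The ethyl ether at O5'' must finally be cleaved in the presence of the O7 methyl ether.
- Comparison: the key step may well be the more reliable of the two. The chosen plan counters with a key step that follows completion of the apigenin unit, so only one heterocycle remains to be made, and with protecting groups that all leave by hydrogenolysis.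

**Alternative 3:** The C2''=C3'' bond of ring F is cut. On heating, the acylphosphorane A7 would attack its neighbouring aryl ester carbonyl in an intramolecular Wittig reaction and, with loss of triphenylphosphine oxide, close the pyranone to give the biaryl ester A6.
- Merits: the closure is neutral and spares acid-labile benzyl ethers. A6 is identical with compound 18, so this road and the chosen one share their last four steps.
- Weak points: the key step solves a ring closure that is routine (the chosen route does it with catalytic acid in step 5) and leaves the real problem, the C3'–C8'' bond, to a hindered cross-coupling on the way to A7. A7 also requires α-halogenation of an electron-rich acetophenone without ring halogenation, and aroylation of a phenol flanked by an aryl and an acyl group.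
- Comparison: if the biaryl coupling worked well, A6 could be reached in fewer than the twelve steps the chosen route needs for 18, and that advantage is real. The chosen plan offers in return independence from that coupling and an unambiguous placement of carbon on C8''.

Key step: step 11

Assumption: the C3'–C8'' axis is treated as configurationally undefined, as in the target structure, and compounds 1, 5, 14 and 20 are taken as purchasable.

## Route

Step 1
Reactants: 1 2',4',6'-trihydroxyacetophenone
Product: 2 4',6'-bis(benzyloxy)-2'-hydroxyacetophenone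
Conditions: BnBr (2.1 equiv), K2CO3, DMF, 0 °C to rt
Reagents that add atoms: benzyl bromide, BrCc1ccccc1
Why: Williamson etherification; the para hydroxyl and one ortho hydroxyl are alkylated, after which the remaining ortho hydroxyl is locked in a hydrogen bond to the acetyl group and stays free when only two equivalents of halide are used.

Step 2
Reactants: 2 4',6'-bis(benzyloxy)-2'-hydroxyacetophenone
Product: 3 2'-(allyloxy)-4',6'-bis(benzyloxy)acetophenone
Conditions: allyl bromide, K2CO3, DMF, 60 °C
Reagents that add atoms: allyl bromide, C=CCBr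
Why: Williamson etherification of the chelated phenol, which reacts once warmed with a reactive allylic halide; no other nucleophilic site remains.

Step 3
Reactants: 3 2'-(allyloxy)-4',6'-bis(benzyloxy)acetophenone
Product: 4 3'-allyl-4',6'-bis(benzyloxy)-2'-hydroxyacetophenone
Conditions: N,N-diethylaniline, 200 °C
Reagents that add atoms: none
Why: Aromatic Claisen rearrangement; the [3,3] shift can only reach C3' because the other ortho carbon carries the acetyl group, and tautomerisation restores the chelated phenol. The new C–C bond is the future C8''–C bond, and benzyl aryl ethers are stable at this temperature.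

Step 4
Reactants: 4 3'-allyl-4',6'-bis(benzyloxy)-2'-hydroxyacetophenone; 5 4-(benzyloxy)benzoyl chloride
Product: 6 1-[3-allyl-4,6-bis(benzyloxy)-2-hydroxyphenyl]-3-[4-(benzyloxy)phenyl]propane-1,3-dione
Conditions: LiN(SiMe3)2 (3.2 equiv), THF, −78 to −10 °C; then 5, −78 °C to rt; aq. HCl
Reagents that add atoms: none
Why: Polyanion acylation of an o-hydroxyacetophenone (a one-flask equivalent of the Baker–Venkataraman sequence); the phenoxide–enolate dianion is acylated at carbon by 5, or at oxygen followed by acyl transfer, and the third equivalent of base deprotonates the 1,3-diketone so that it is not acylated again.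

Step 5
Reactants: 6 1-[3-allyl-4,6-bis(benzyloxy)-2-hydroxyphenyl]-3-[4-(benzyloxy)phenyl]propane-1,3-dione
Product: 7 8-allyl-5,7-bis(benzyloxy)-2-[4-(benzyloxy)phenyl]chromen-4-one
Conditions: TsOH·H2O (10 mol%), toluene, 80 °C
Reagents that add atoms: none
Why: Acid-catalysed cyclodehydration; the only phenol adds to the aroyl carbonyl (6-exo-trig) and water is lost to give the pyranone, so the allyl group must sit on C8. Catalytic sulfonic acid in toluene is mild enough for the 5-O-benzyl ether and does not add the phenol to the allyl group.

Step 6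
Reactants: 7 8-allyl-5,7-bis(benzyloxy)-2-[4-(benzyloxy)phenyl]chromen-4-one
Product: 9 2-[5,7-bis(benzyloxy)-2-[4-(benzyloxy)phenyl]-4-oxochromen-8-yl]acetaldehyde, via racemic vicinal diol 8 (not isolated)
Conditions: OsO4 (2 mol%), NaIO4 (4 equiv), 2,6-lutidine, dioxane/H2O 3:1, rt
Reagents that add atoms: osmium tetroxide, O=[Os](=O)(=O)=O (delivers the aldehyde oxygen and is regenerated by NaIO4)
Why: Lemieux–Johnson oxidation; the terminal alkene is dihydroxylated far faster than the electron-poor pyranone C2=C3 bond, periodate cleaves diol 8 in situ, and lutidine suppresses over-oxidation of the arylacetaldehyde.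

Step 7
Reactants: 9 2-[5,7-bis(benzyloxy)-2-[4-(benzyloxy)phenyl]-4-oxochromen-8-yl]acetaldehyde
Product: 10 5,7-bis(benzyloxy)-2-[4-(benzyloxy)phenyl]-8-(2-hydroxybut-3-yn-1-yl)chromen-4-one (racemic)
Conditions: ethynylmagnesium bromide (1.3 equiv), THF, −78 °C; aq. NH4Cl
Reagents that add atoms: ethynylmagnesium bromide, C#C[Mg]Br
Why: Grignard addition to an aldehyde; at −78 °C the aldehyde is much more electrophilic than the vinylogous-ester carbonyl of the pyranone. The carbinol centre forms as a racemate and is removed in step 8.

Step 8
Reactants: 10 5,7-bis(benzyloxy)-2-[4-(benzyloxy)phenyl]-8-(2-hydroxybut-3-yn-1-yl)chromen-4-one (racemic)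
Product: 11 5,7-bis(benzyloxy)-2-[4-(benzyloxy)phenyl]-8-(2-oxobut-3-yn-1-yl)chromen-4-one
Conditions: Dess–Martin periodinane, NaHCO3, CH2Cl2, 0 °C to rt
Reagents that add atoms: none
Why: Dess–Martin oxidation of a secondary propargylic alcohol; the buffered, near-neutral conditions leave the benzylic α-hydrogens and the terminal alkyne alone.

Step 9
Reactants: 11 5,7-bis(benzyloxy)-2-[4-(benzyloxy)phenyl]-8-(2-oxobut-3-yn-1-yl)chromen-4-one
Product: 12 5,7-bis(benzyloxy)-2-[4-(benzyloxy)phenyl]-8-[(3E)-4-methoxy-2-oxobut-3-en-1-yl]chromen-4-one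
Conditions: MeOH, DABCO (10 mol%), CH2Cl2, 0 °C to rt
Reagents that add atoms: methanol, CO
Why: Amine-catalysed oxa-Michael addition of an alcohol to a terminal ynone; the β-ammonium enolate formed with DABCO is displaced by methanol to give the thermodynamically favoured E β-methoxy enone.

Step 10
Reactants: 12 5,7-bis(benzyloxy)-2-[4-(benzyloxy)phenyl]-8-[(3E)-4-methoxy-2-oxobut-3-en-1-yl]chromen-4-one
Product: 13 8-[(1Z,3E)-2-(tert-butyldimethylsilyloxy)-4-methoxybuta-1,3-dienyl]-5,7-bis(benzyloxy)-2-[4-(benzyloxy)phenyl]chromen-4-one
Conditions: TBSOTf (1.3 equiv), Et3N (3 equiv), Et2O, −78 to 0 °C; used directly after filtration through Et3N-deactivated silica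
Reagents that add atoms: tert-butyldimethylsilyl trifluoromethanesulfonate, CC(C)(C)[Si](C)(C)OS(=O)(=O)C(F)(F)F
Why: Soft enolisation and O-silylation, the standard route to 1-methoxy-3-silyloxybutadienes from β-methoxy enones; only the benzylic CH2 can enolise. The Z enol ether (aryl cis to the silyloxy group) is favoured because it keeps the twisted aryl group away from the methoxyvinyl unit, and excess amine keeps the silyl triflate from activating the pyranone carbonyl.

Step 11
Reactants: 13 8-[(1Z,3E)-2-(tert-butyldimethylsilyloxy)-4-methoxybuta-1,3-dienyl]-5,7-bis(benzyloxy)-2-[4-(benzyloxy)phenyl]chromen-4-one; 14 methyl propiolate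
Product: 16 methyl 4-(tert-butyldimethylsilyloxy)-3-[5,7-bis(benzyloxy)-2-[4-(benzyloxy)phenyl]-4-oxochromen-8-yl]benzoate, via cis cycloadduct 15 (not isolated)
Conditions: 14 (5 equiv), BHT (cat.), toluene, 120 °C, sealed tube
Reagents that add atoms: none
Why: Thermal Diels–Alder cycloaddition of the electron-rich diene 13 with the electron-poor alkyne 14 followed by aromatisation; the closest known reaction type is the benzannulation of 1-methoxy-3-silyloxybutadienes with propiolates to 4-silyloxybenzoates. The silyloxy group on C3 and the methoxy group on C1 both raise the electron density at C4, so this flavonyl-bearing terminus bonds to the β carbon of 14 and the methoxy-bearing C1 to the α carbon in a concerted, asynchronous transition state. Ring B is closed by this intermolecular suprafacial [4+2] addition, which forms C2'–C3' and C1'–C6' and gives the cis-disubstituted cyclohexa-1,4-diene 15. The two sp3 centres of 15 are transient: the allylic methoxy group ionises with help from the silyl enol ether and the doubly allylic, benzylic hydrogen on the flavonyl-bearing carbon is lost, so methanol leaves and no stereocentre remains. The selectivity required is orientation (ester para and flavonyl ortho to the silyloxy group), and the two oxygen donors secure it against the weaker opposite preference of a 1-aryl diene. The 1Z,3E geometry places the flavonyl and methoxy groups on the outside of the s-cis diene, the only arrangement in which so large a substituent allows cycloaddition; the pyranone C2=C3 bonds are poor dienophiles and are not expected to compete.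

Step 12
Reactants: 16 methyl 4-(tert-butyldimethylsilyloxy)-3-[5,7-bis(benzyloxy)-2-[4-(benzyloxy)phenyl]-4-oxochromen-8-yl]benzoate
Product: 18 methyl 4-(benzyloxy)-3-[5,7-bis(benzyloxy)-2-[4-(benzyloxy)phenyl]-4-oxochromen-8-yl]benzoate, via caesium phenoxide 17 (not isolated)
Conditions: CsF (3 equiv), BnBr (1.5 equiv), DMF, rt
Reagents that add atoms: benzyl bromide, BrCc1ccccc1
Why: Fluoride cleaves the aryl silyl ether to phenoxide 17, which is benzylated in the same flask (Williamson etherification); the methyl ester and the pyranone are inert to fluoride.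

Step 13
Reactants: 18 methyl 4-(benzyloxy)-3-[5,7-bis(benzyloxy)-2-[4-(benzyloxy)phenyl]-4-oxochromen-8-yl]benzoate
Product: 19 4-(benzyloxy)-3-[5,7-bis(benzyloxy)-2-[4-(benzyloxy)phenyl]-4-oxochromen-8-yl]benzoic acid
Conditions: LiOH·H2O (5 equiv), THF/MeOH/H2O, 45 °C; then 1 M HCl
Reagents that add atoms: lithium hydroxide, [Li+].[OH-]
Why: Saponification of an unhindered methyl benzoate; dilute LiOH at moderate temperature does not open the pyranone, which needs hot concentrated alkali.

Step 14
Reactants: 19 4-(benzyloxy)-3-[5,7-bis(benzyloxy)-2-[4-(benzyloxy)phenyl]-4-oxochromen-8-yl]benzoic acid; 20 2',6'-dihydroxy-4'-methoxyacetophenone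
Product: 22 1-[4-(benzyloxy)-3-[5,7-bis(benzyloxy)-2-[4-(benzyloxy)phenyl]-4-oxochromen-8-yl]phenyl]-3-(2,6-dihydroxy-4-methoxyphenyl)propane-1,3-dione, via acid chloride 21 (not isolated)
Conditions: 19, (COCl)2, DMF (cat.), CH2Cl2, 0 °C to rt, concentrate; separately 20, LiN(SiMe3)2 (4.2 equiv), THF, −78 to −10 °C; add 21 in THF, −78 °C to rt; aq. HCl
Reagents that add atoms: none
Why: Acid chloride formation followed by the polyanion acylation used in step 4; four equivalents of base give the bis-phenoxide enolate of 20 and deprotonate the product diketone, and at −78 °C the acid chloride is far more electrophilic than the pyranone of the apigenin unit. The O7 methyl ether enters here, unprotected and at the right oxygen.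

Step 15
Reactants: 22 1-[4-(benzyloxy)-3-[5,7-bis(benzyloxy)-2-[4-(benzyloxy)phenyl]-4-oxochromen-8-yl]phenyl]-3-(2,6-dihydroxy-4-methoxyphenyl)propane-1,3-dione
Product: 23 2-[4-(benzyloxy)-3-[5,7-bis(benzyloxy)-2-[4-(benzyloxy)phenyl]-4-oxochromen-8-yl]phenyl]-5-hydroxy-7-methoxychromen-4-one
Conditions: TsOH·H2O (20 mol%), toluene, 90 °C
Reagents that add atoms: none
Why: Acid-catalysed cyclodehydration closing ring C; the two phenols of 22 are equivalent, so either gives the same 5-hydroxy-7-methoxyflavone, and the remaining phenol ends as the chelated 5-OH. Any acid-induced loss of a benzyl group would be harmless, since all are removed in step 16.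

Step 16
Reactants: 23 2-[4-(benzyloxy)-3-[5,7-bis(benzyloxy)-2-[4-(benzyloxy)phenyl]-4-oxochromen-8-yl]phenyl]-5-hydroxy-7-methoxychromen-4-one
Product: 24 sequoiaflavone
Conditions: H2 (1 atm), 10% Pd/C, THF/MeOH, rt
Reagents that add atoms: none
Why: Hydrogenolysis of four aryl benzyl ethers; the aryl methyl ether is inert, and at ambient pressure and temperature the pyranone C2=C3 bonds are not expected to be reduced.

## Compound list

1 | 2',4',6'-trihydroxyacetophenone | CC(=O)c1c(O)cc(O)cc1O | starting material
2 | 4',6'-bis(benzyloxy)-2'-hydroxyacetophenone | CC(=O)c1c(O)cc(OCc2ccccc2)cc1OCc1ccccc1 | intermediate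
3 | 2'-(allyloxy)-4',6'-bis(benzyloxy)acetophenone | CC(=O)c1c(OCC=C)cc(OCc2ccccc2)cc1OCc1ccccc1 | intermediate
4 | 3'-allyl-4',6'-bis(benzyloxy)-2'-hydroxyacetophenone | CC(=O)c1c(O)c(CC=C)c(OCc2ccccc2)cc1OCc1ccccc1 | intermediate
5 | 4-(benzyloxy)benzoyl chloride | O=C(Cl)c1ccc(OCc2ccccc2)cc1 | starting material
6 | 1-[3-allyl-4,6-bis(benzyloxy)-2-hydroxyphenyl]-3-[4-(benzyloxy)phenyl]propane-1,3-dione | O=C(CC(=O)c1ccc(OCc2ccccc2)cc1)c1c(O)c(CC=C)c(OCc2ccccc2)cc1OCc1ccccc1 | intermediate
7 | 8-allyl-5,7-bis(benzyloxy)-2-[4-(benzyloxy)phenyl]chromen-4-one | C=CCc1c(OCc2ccccc2)cc(OCc2ccccc2)c2c(=O)cc(-c3ccc(OCc4ccccc4)cc3)oc12 | intermediate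
8 | 5,7-bis(benzyloxy)-2-[4-(benzyloxy)phenyl]-8-(2,3-dihydroxypropyl)chromen-4-one (racemic; not isolated) | OCC(O)Cc1c(OCc2ccccc2)cc(OCc2ccccc2)c2c(=O)cc(-c3ccc(OCc4ccccc4)cc3)oc12 | intermediate
9 | 2-[5,7-bis(benzyloxy)-2-[4-(benzyloxy)phenyl]-4-oxochromen-8-yl]acetaldehyde | O=CCc1c(OCc2ccccc2)cc(OCc2ccccc2)c2c(=O)cc(-c3ccc(OCc4ccccc4)cc3)oc12 | intermediate
10 | 5,7-bis(benzyloxy)-2-[4-(benzyloxy)phenyl]-8-(2-hydroxybut-3-yn-1-yl)chromen-4-one (racemic) | C#CC(O)Cc1c(OCc2ccccc2)cc(OCc2ccccc2)c2c(=O)cc(-c3ccc(OCc4ccccc4)cc3)oc12 | intermediate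
11 | 5,7-bis(benzyloxy)-2-[4-(benzyloxy)phenyl]-8-(2-oxobut-3-yn-1-yl)chromen-4-one | C#CC(=O)Cc1c(OCc2ccccc2)cc(OCc2ccccc2)c2c(=O)cc(-c3ccc(OCc4ccccc4)cc3)oc12 | intermediate
12 | 5,7-bis(benzyloxy)-2-[4-(benzyloxy)phenyl]-8-[(3E)-4-methoxy-2-oxobut-3-en-1-yl]chromen-4-one | CO/C=C/C(=O)Cc1c(OCc2ccccc2)cc(OCc2ccccc2)c2c(=O)cc(-c3ccc(OCc4ccccc4)cc3)oc12 | intermediate
13 | 8-[(1Z,3E)-2-(tert-butyldimethylsilyloxy)-4-methoxybuta-1,3-dienyl]-5,7-bis(benzyloxy)-2-[4-(benzyloxy)phenyl]chromen-4-one | CO/C=C/C(O[Si](C)(C)C(C)(C)C)=C/c1c(OCc2ccccc2)cc(OCc2ccccc2)c2c(=O)cc(-c3ccc(OCc4ccccc4)cc3)oc12 | intermediate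
14 | methyl propiolate | C#CC(=O)OC | starting material
15 | methyl cis-3-[5,7-bis(benzyloxy)-2-[4-(benzyloxy)phenyl]-4-oxochromen-8-yl]-4-(tert-butyldimethylsilyloxy)-6-methoxycyclohexa-1,4-diene-1-carboxylate (racemic, one enantiomer drawn; not isolated) | COC(=O)C1=C[C@@H](c2c(OCc3ccccc3)cc(OCc3ccccc3)c3c(=O)cc(-c4ccc(OCc5ccccc5)cc4)oc23)C(O[Si](C)(C)C(C)(C)C)=C[C@H]1OC | intermediate
16 | methyl 4-(tert-butyldimethylsilyloxy)-3-[5,7-bis(benzyloxy)-2-[4-(benzyloxy)phenyl]-4-oxochromen-8-yl]benzoate | COC(=O)c1ccc(O[Si](C)(C)C(C)(C)C)c(-c2c(OCc3ccccc3)cc(OCc3ccccc3)c3c(=O)cc(-c4ccc(OCc5ccccc5)cc4)oc23)c1 | intermediate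
17 | caesium 2-[5,7-bis(benzyloxy)-2-[4-(benzyloxy)phenyl]-4-oxochromen-8-yl]-4-(methoxycarbonyl)phenoxide (not isolated) | COC(=O)c1ccc([O-])c(-c2c(OCc3ccccc3)cc(OCc3ccccc3)c3c(=O)cc(-c4ccc(OCc5ccccc5)cc4)oc23)c1.[Cs+] | intermediate
18 | methyl 4-(benzyloxy)-3-[5,7-bis(benzyloxy)-2-[4-(benzyloxy)phenyl]-4-oxochromen-8-yl]benzoate | COC(=O)c1ccc(OCc2ccccc2)c(-c2c(OCc3ccccc3)cc(OCc3ccccc3)c3c(=O)cc(-c4ccc(OCc5ccccc5)cc4)oc23)c1 | intermediate
19 | 4-(benzyloxy)-3-[5,7-bis(benzyloxy)-2-[4-(benzyloxy)phenyl]-4-oxochromen-8-yl]benzoic acid | O=C(O)c1ccc(OCc2ccccc2)c(-c2c(OCc3ccccc3)cc(OCc3ccccc3)c3c(=O)cc(-c4ccc(OCc5ccccc5)cc4)oc23)c1 | intermediate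
20 | 2',6'-dihydroxy-4'-methoxyacetophenone | COc1cc(O)c(C(C)=O)c(O)c1 | starting material
21 | 4-(benzyloxy)-3-[5,7-bis(benzyloxy)-2-[4-(benzyloxy)phenyl]-4-oxochromen-8-yl]benzoyl chloride (not isolated) | O=C(Cl)c1ccc(OCc2ccccc2)c(-c2c(OCc3ccccc3)cc(OCc3ccccc3)c3c(=O)cc(-c4ccc(OCc5ccccc5)cc4)oc23)c1 | intermediate
22 | 1-[4-(benzyloxy)-3-[5,7-bis(benzyloxy)-2-[4-(benzyloxy)phenyl]-4-oxochromen-8-yl]phenyl]-3-(2,6-dihydroxy-4-methoxyphenyl)propane-1,3-dione | COc1cc(O)c(C(=O)CC(=O)c2ccc(OCc3ccccc3)c(-c3c(OCc4ccccc4)cc(OCc4ccccc4)c4c(=O)cc(-c5ccc(OCc6ccccc6)cc5)oc34)c2)c(O)c1 | intermediate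
23 | 2-[4-(benzyloxy)-3-[5,7-bis(benzyloxy)-2-[4-(benzyloxy)phenyl]-4-oxochromen-8-yl]phenyl]-5-hydroxy-7-methoxychromen-4-one (4',5'',7'',4'''-tetra-O-benzylsequoiaflavone) | COc1cc(O)c2c(=O)cc(-c3ccc(OCc4ccccc4)c(-c4c(OCc5ccccc5)cc(OCc5ccccc5)c5c(=O)cc(-c6ccc(OCc7ccccc7)cc6)oc45)c3)oc2c1 | intermediate
24 | sequoiaflavone | COc1cc(O)c2c(=O)cc(-c3ccc(O)c(-c4c(O)cc(O)c5c(=O)cc(-c6ccc(O)cc6)oc45)c3)oc2c1 | target

## Step count and least certain steps

Total step count: 16. Longest linear sequence: 16 steps (1 to 24); 5, 14 and 20 enter directly as purchased materials.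

**Step 11 (key step).** The aryl group on the diene terminus is twisted and has two ortho substituents, so bond formation at that carbon may be slow. Over the long heating this would need, the silyl dienol ether could hydrolyse or isomerise, the propiolate could oligomerise, and the aryl group could erode the orientation. The preceding silylation (step 10) could also suffer if the silyl triflate activates the pyranone carbonyl.

The fallback uses a much more reactive diene class and needs no silyl triflate. It sets out from 11. Dimethylamine in THF adds to the ynone to give the vinylogous amide 5,7-bis(benzyloxy)-2-[4-(benzyloxy)phenyl]-8-[(3E)-4-(dimethylamino)-2-oxobut-3-en-1-yl]chromen-4-one F1. Deprotonation with KN(SiMe3)2 at −78 °C and trapping with TBSCl gives the 1-amino-3-silyloxydiene 8-[(1Z,3E)-2-(tert-butyldimethylsilyloxy)-4-(dimethylamino)buta-1,3-dienyl]-5,7-bis(benzyloxy)-2-[4-(benzyloxy)phenyl]chromen-4-one F2. Such dienes add to propiolates near room temperature with the same orientation; with 14 the adduct methyl cis-3-[5,7-bis(benzyloxy)-2-[4-(benzyloxy)phenyl]-4-oxochromen-8-yl]-4-(tert-butyldimethylsilyloxy)-6-(dimethylamino)cyclohexa-1,4-diene-1-carboxylate F3 should lose dimethylamine and return to the route at 16.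

**Step 7.** The arylacetaldehyde 9 has acidic benzylic α-hydrogens, so the Grignard reagent may enolise it instead of adding, the enolate may undergo aldol self-condensation, and excess reagent may attack the pyranone carbonyl.

The fallback sets out from 9 and changes the oxidation level at which the alkyne is introduced. Pinnick oxidation (NaClO2, NaH2PO4, 2-methyl-2-butene) gives 2-[5,7-bis(benzyloxy)-2-[4-(benzyloxy)phenyl]-4-oxochromen-8-yl]acetic acid F4. Carbodiimide coupling with N,O-dimethylhydroxylamine gives the Weinreb amide 2-[5,7-bis(benzyloxy)-2-[4-(benzyloxy)phenyl]-4-oxochromen-8-yl]-N-methoxy-N-methylacetamide F5. Ethynylmagnesium bromide then converts F5 through its stable chelate directly into the ynone. The fallback comes back to the route at 11, so 10 and step 8 are bypassed.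

**Step 14.** The phenoxide oxygens of the polyanion may be acylated in place of the enolate carbon, a second acylation may occur, or the valuable acid chloride may be consumed incompletely; excess amide base may also attack the pyranone.

The fallback sets out from 19 and separates the acyl transfer into two controlled events. Esterification with 20 (EDC, DMAP, CH2Cl2) acylates one of the two equivalent phenols and gives 2-acetyl-3-hydroxy-5-methoxyphenyl 4-(benzyloxy)-3-[5,7-bis(benzyloxy)-2-[4-(benzyloxy)phenyl]-4-oxochromen-8-yl]benzoate F6. A Baker–Venkataraman rearrangement (powdered KOH, pyridine, 50 °C) then moves the acyl group intramolecularly to carbon. The fallback comes back to the route at 22.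

**Step 16.** Partly debenzylated intermediates may precipitate and stall the hydrogenolysis, or prolonged exposure may begin to saturate a pyranone C2=C3 bond.

The fallback sets out from 23 and replaces hydrogenolysis by Lewis-acid ether cleavage: BCl3 with pentamethylbenzene as cation scavenger in CH2Cl2 at −78 °C removes aryl benzyl ethers, while the O7 methyl ether, which is not peri to a carbonyl, is retained. It arrives at 24 without any new intermediate.

## Further compounds

F1 | step 11 | 5,7-bis(benzyloxy)-2-[4-(benzyloxy)phenyl]-8-[(3E)-4-(dimethylamino)-2-oxobut-3-en-1-yl]chromen-4-one | CN(C)/C=C/C(=O)Cc1c(OCc2ccccc2)cc(OCc2ccccc2)c2c(=O)cc(-c3ccc(OCc4ccccc4)cc3)oc12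
F2 | step 11 | 8-[(1Z,3E)-2-(tert-butyldimethylsilyloxy)-4-(dimethylamino)buta-1,3-dienyl]-5,7-bis(benzyloxy)-2-[4-(benzyloxy)phenyl]chromen-4-one | CN(C)/C=C/C(O[Si](C)(C)C(C)(C)C)=C/c1c(OCc2ccccc2)cc(OCc2ccccc2)c2c(=O)cc(-c3ccc(OCc4ccccc4)cc3)oc12
F3 | step 11 | methyl cis-3-[5,7-bis(benzyloxy)-2-[4-(benzyloxy)phenyl]-4-oxochromen-8-yl]-4-(tert-butyldimethylsilyloxy)-6-(dimethylamino)cyclohexa-1,4-diene-1-carboxylate (racemic, one enantiomer drawn) | COC(=O)C1=C[C@@H](c2c(OCc3ccccc3)cc(OCc3ccccc3)c3c(=O)cc(-c4ccc(OCc5ccccc5)cc4)oc23)C(O[Si](C)(C)C(C)(C)C)=C[C@H]1N(C)C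
F4 | step 7 | 2-[5,7-bis(benzyloxy)-2-[4-(benzyloxy)phenyl]-4-oxochromen-8-yl]acetic acid | O=C(O)Cc1c(OCc2ccccc2)cc(OCc2ccccc2)c2c(=O)cc(-c3ccc(OCc4ccccc4)cc3)oc12
F5 | step 7 | 2-[5,7-bis(benzyloxy)-2-[4-(benzyloxy)phenyl]-4-oxochromen-8-yl]-N-methoxy-N-methylacetamide | CON(C)C(=O)Cc1c(OCc2ccccc2)cc(OCc2ccccc2)c2c(=O)cc(-c3ccc(OCc4ccccc4)cc3)oc12
F6 | step 14 | 2-acetyl-3-hydroxy-5-methoxyphenyl 4-(benzyloxy)-3-[5,7-bis(benzyloxy)-2-[4-(benzyloxy)phenyl]-4-oxochromen-8-yl]benzoate | COc1cc(O)c(C(C)=O)c(OC(=O)c2ccc(OCc3ccccc3)c(-c3c(OCc4ccccc4)cc(OCc4ccccc4)c4c(=O)cc(-c5ccc(OCc6ccccc6)cc5)oc34)c2)c1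
F0 | step 16 | none | none
A1 | alternative 1 | 5,4',5'',7'',4'''-penta-O-benzylsequoiaflavone | COc1cc(OCc2ccccc2)c2c(=O)cc(-c3ccc(OCc4ccccc4)c(-c4c(OCc5ccccc5)cc(OCc5ccccc5)c5c(=O)cc(-c6ccc(OCc7ccccc7)cc6)oc45)c3)oc2c1
A2 | alternative 1 | (E)-1-[2-(benzyloxy)-6-hydroxy-4-methoxyphenyl]-3-[4-(benzyloxy)-3-[4,6-bis(benzyloxy)-2-hydroxy-3-[(E)-3-[4-(benzyloxy)phenyl]prop-2-enoyl]phenyl]phenyl]prop-2-en-1-one (bichalcone) | COc1cc(O)c(C(=O)/C=C/c2ccc(OCc3ccccc3)c(-c3c(OCc4ccccc4)cc(OCc4ccccc4)c(C(=O)/C=C/c4ccc(OCc5ccccc5)cc4)c3O)c2)c(OCc2ccccc2)c1
A3 | alternative 2 | tert-butyl 4-(benzyloxy)-3-[4-ethoxy-2-hydroxy-6-(triisopropylsilyloxy)phenyl]benzoate | CCOc1cc(O)c(-c2cc(C(=O)OC(C)(C)C)ccc2OCc2ccccc2)c(O[Si](C(C)C)(C(C)C)C(C)C)c1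
A4 | alternative 2 | 3-ethoxycyclobut-2-en-1-one | CCOC1=CC(=O)C1
A5 | alternative 2 | tert-butyl 4-(benzyloxy)-3-[(triisopropylsilyloxy)ethynyl]benzoate | CC(C)(C)OC(=O)c1ccc(OCc2ccccc2)c(C#CO[Si](C(C)C)(C(C)C)C(C)C)c1
A6 | alternative 3 | methyl 4-(benzyloxy)-3-[5,7-bis(benzyloxy)-2-[4-(benzyloxy)phenyl]-4-oxochromen-8-yl]benzoate (identical with 18) | COC(=O)c1ccc(OCc2ccccc2)c(-c2c(OCc3ccccc3)cc(OCc3ccccc3)c3c(=O)cc(-c4ccc(OCc5ccccc5)cc4)oc23)c1
A7 | alternative 3 | methyl 4-(benzyloxy)-3-[4,6-bis(benzyloxy)-2-[4-(benzyloxy)benzoyloxy]-3-[2-(triphenylphosphoranylidene)acetyl]phenyl]benzoate | COC(=O)c1ccc(OCc2ccccc2)c(-c2c(OCc3ccccc3)cc(OCc3ccccc3)c(C(=O)C=P(c3ccccc3)(c3ccccc3)c3ccccc3)c2OC(=O)c2ccc(OCc3ccccc3)cc2)c1
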